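**Strategy.** The synthesis rests on disconnecting the aryl ketone bond C4–C4a of pyranone ring C. An aryl bromide whose ether oxygen O1 carries a CH2–C(aryl)(CO2allyl)2 unit is lithiated at C4a; the aryllithium attacks one of the two enantiotopic allyl esters and closes ring C in one operation. The step exploits the ortho relation of O1 (on C8a) and C4a on ring A and the fact that C3 is the enolizable α-carbon of the C4 ketone: the second ester blocks C3 during the anionic closure and then serves as the handle for a palladium-catalysed decarboxylative enantioselective protonation that sets (S)-C3 last.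

Key step: step 8

Assumption: in step 9 the (S)-ligand is taken to deliver the (3S)-ketone; if the sense of induction on this substrate is the opposite, the (R)-ligand is used with no other change. Compounds drawn without a descriptor at C3 are racemates.

**Route**

Step 1
Reactants: 1 4-bromo-3-methoxyphenol
Product: 2 (4-bromo-3-methoxyphenoxy)triisopropylsilane
Conditions: TIPSCl, imidazole, DMF, rt
Reagents that add atoms: triisopropylsilyl chloride, CC(C)[Si](Cl)(C(C)C)C(C)C
Why: Imidazole-promoted silylation of the phenol (standard silyl ether protection) should give an aryl TIPS ether that withstands the bases and the organolithium used later.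

Step 2
Reactants: 2 (4-bromo-3-methoxyphenoxy)triisopropylsilane; 3 dimethyl malonate
Product: 4 dimethyl 2-{2-methoxy-4-[(triisopropylsilyl)oxy]phenyl}malonate
Conditions: Pd(OAc)2 (2 mol %), P(t-Bu)3·HBF4 (4 mol %), K3PO4, toluene, 80 °C
Reagents that add atoms: none
Why: Palladium-catalysed α-arylation of a malonate enolate with a bulky electron-rich phosphine accepts the electron-rich ortho-methoxy aryl bromide, and the mild base K3PO4 spares the silyl ether.

Step 3
Reactants: 4 dimethyl 2-{2-methoxy-4-[(triisopropylsilyl)oxy]phenyl}malonate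
Product: 5 diallyl 2-{2-methoxy-4-[(triisopropylsilyl)oxy]phenyl}malonate
Conditions: allyl alcohol (excess), Bu2SnO (10 mol %), toluene, reflux, removal of MeOH
Reagents that add atoms: allyl alcohol, C=CCO
Why: Tin-catalysed transesterification driven by removal of methanol should exchange both esters; the allyl esters cannot be brought in during step 2 because zerovalent palladium would ionise them.

Step 4
Reactants: 5 diallyl 2-{2-methoxy-4-[(triisopropylsilyl)oxy]phenyl}malonate
Product: 6 diallyl 2-(hydroxymethyl)-2-{2-methoxy-4-[(triisopropylsilyl)oxy]phenyl}malonate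
Conditions: (CH2O)n, DBU (10 mol %), THF, 0 °C to rt; AcOH before work-up
Reagents that add atoms: formaldehyde (as paraformaldehyde), C=O
Why: Base-catalysed aldol-type hydroxymethylation of the acidic malonate C–H should create the quaternary carbon (future C3) and the C2 carbinol, and acidification before work-up suppresses the retro-aldol reaction.

Step 5
Reactants: 7 4-bromobenzene-1,3-diol (4-bromoresorcinol); 8 geraniol
Product: 9 4-bromo-6-[(2E)-3,7-dimethylocta-2,6-dien-1-yl]benzene-1,3-diol
Conditions: BF3·OEt2 (0.5 equiv), 1,4-dioxane, rt, short reaction time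
Reagents that add atoms: none
Why: Friedel–Crafts allylation of the resorcinol by the geranyl cation equivalent should occur at C6 of 7, which is ortho and para to the two hydroxyls and unhindered, because bromine blocks C4 and the site between the hydroxyls is crowded; the E-olefin is retained under these dioxane-moderated conditions.

Step 6
Reactants: 6 diallyl 2-(hydroxymethyl)-2-{2-methoxy-4-[(triisopropylsilyl)oxy]phenyl}malonate; 9 4-bromo-6-[(2E)-3,7-dimethylocta-2,6-dien-1-yl]benzene-1,3-diol
Product: 10 diallyl 2-({2-bromo-4-[(2E)-3,7-dimethylocta-2,6-dien-1-yl]-5-hydroxyphenoxy}methyl)-2-{2-methoxy-4-[(triisopropylsilyl)oxy]phenyl}malonate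
Conditions: PPh3, DIAD, toluene, 0 °C to 80 °C (9 in slight excess)
Reagents that add atoms: none
Why: Mitsunobu etherification should alkylate the hydroxyl ortho to bromine, the more acidic of the two phenols, and heating is used because the carbinol is neopentylic.

Step 7
Reactants: 10 diallyl 2-({2-bromo-4-[(2E)-3,7-dimethylocta-2,6-dien-1-yl]-5-hydroxyphenoxy}methyl)-2-{2-methoxy-4-[(triisopropylsilyl)oxy]phenyl}malonate
Product: 11 diallyl 2-({2-bromo-4-[(2E)-3,7-dimethylocta-2,6-dien-1-yl]-5-[(triisopropylsilyl)oxy]phenoxy}methyl)-2-{2-methoxy-4-[(triisopropylsilyl)oxy]phenyl}malonate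
Conditions: TIPSOTf, 2,6-lutidine, CH2Cl2, 0 °C
Reagents that add atoms: triisopropylsilyl trifluoromethanesulfonate, CC(C)[Si](OS(=O)(=O)C(F)(F)F)(C(C)C)C(C)C
Why: Silyl triflate with a hindered base should silylate the remaining ortho-substituted phenol, so that no acidic O–H is present in the lithiation (standard silyl ether protection).

Step 8
Reactants: 11 diallyl 2-({2-bromo-4-[(2E)-3,7-dimethylocta-2,6-dien-1-yl]-5-[(triisopropylsilyl)oxy]phenoxy}methyl)-2-{2-methoxy-4-[(triisopropylsilyl)oxy]phenyl}malonate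
Product: 14 allyl 6-[(2E)-3,7-dimethylocta-2,6-dien-1-yl]-3-{2-methoxy-4-[(triisopropylsilyl)oxy]phenyl}-4-oxo-7-[(triisopropylsilyl)oxy]chromane-3-carboxylate (racemic), via aryllithium 12 (not isolated), via lithium hemiketal 13 (not isolated)
Conditions: n-BuLi (1.05 equiv), THF/Et2O, −100 °C, then −78 °C; AcOH in THF, −78 °C
Reagents that add atoms: none
Why: Bromine–lithium exchange at −100 °C should outrun addition of n-BuLi to the hindered malonate esters and give aryllithium 12, which adds to one allyl ester carbonyl; lithium hemiketal 13 keeps the carbonyl masked until the cold acetic acid quench releases ketone 14 and allyl alcohol. The closest known reaction type is the Parham cyclisation of ortho-haloaryl esters to benzo-fused ketones. Ring C is the only ring closed, in the 6-exo-trig mode. C3 becomes a quaternary stereocentre without control, because the two esters are enantiotopic and the racemate is intended (C3 is set again in step 9). The step needs chemoselectivity (exchange before carbonyl addition, a single addition, no proton transfer or β-elimination of the aryloxide), which is secured by the low temperature, by the absence of any C–H on C3 and by the persistence of 13; the site of metalation is fixed by the bromine at C4a. Warming before the quench is avoided because lithium allyloxide would open the non-enolisable β-keto ester by retro-Claisen cleavage.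

Step 9
Reactants: 14 allyl 6-[(2E)-3,7-dimethylocta-2,6-dien-1-yl]-3-{2-methoxy-4-[(triisopropylsilyl)oxy]phenyl}-4-oxo-7-[(triisopropylsilyl)oxy]chromane-3-carboxylate (racemic)
Product: 15 (3S)-6-[(2E)-3,7-dimethylocta-2,6-dien-1-yl]-3-{2-methoxy-4-[(triisopropylsilyl)oxy]phenyl}-7-[(triisopropylsilyl)oxy]chroman-4-one
Conditions: Pd2(dba)3 (5 mol %), (S)-t-BuPHOX [(S)-4-tert-butyl-2-(2-diphenylphosphinophenyl)-4,5-dihydrooxazole] (12.5 mol %), Meldrum's acid (2.5 equiv), 1,4-dioxane, rt
Reagents that add atoms: none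
Why: Palladium-catalysed decarboxylative asymmetric protonation of an α-aryl β-keto allyl ester: ionisation of the allyl ester by zerovalent palladium and loss of CO2 unmask the C3 enolate in the chiral pocket of the PHOX-bound metal, where Meldrum's acid should deliver the proton to one enantioface and scavenge the allyl group, the neutral medium keeping the new (S)-centre from racemising.

Step 10
Reactants: 15 (3S)-6-[(2E)-3,7-dimethylocta-2,6-dien-1-yl]-3-{2-methoxy-4-[(triisopropylsilyl)oxy]phenyl}-7-[(triisopropylsilyl)oxy]chroman-4-one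
Product: 16 (3S)-6-[(2E)-3,7-dimethylocta-2,6-dien-1-yl]-7-hydroxy-3-(4-hydroxy-2-methoxyphenyl)chroman-4-one (target, CNP0292854.1)
Conditions: Et3N·3HF, THF, 0 °C to rt; non-basic work-up
Reagents that add atoms: none
Why: Fluoride-mediated desilylation should cleave both aryl silyl ethers in a slightly acidic medium that neither enolises C3 nor protonates the geranyl olefins.

**Compound list**

1 | 4-bromo-3-methoxyphenol | COc1cc(O)ccc1Br | starting material
2 | (4-bromo-3-methoxyphenoxy)triisopropylsilane | COc1cc(O[Si](C(C)C)(C(C)C)C(C)C)ccc1Br | intermediate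
3 | dimethyl malonate | COC(=O)CC(=O)OC | starting material
4 | dimethyl 2-{2-methoxy-4-[(triisopropylsilyl)oxy]phenyl}malonate | COc1cc(O[Si](C(C)C)(C(C)C)C(C)C)ccc1C(C(=O)OC)C(=O)OC | intermediate
5 | diallyl 2-{2-methoxy-4-[(triisopropylsilyl)oxy]phenyl}malonate | COc1cc(O[Si](C(C)C)(C(C)C)C(C)C)ccc1C(C(=O)OCC=C)C(=O)OCC=C | intermediate
6 | diallyl 2-(hydroxymethyl)-2-{2-methoxy-4-[(triisopropylsilyl)oxy]phenyl}malonate | COc1cc(O[Si](C(C)C)(C(C)C)C(C)C)ccc1C(CO)(C(=O)OCC=C)C(=O)OCC=C | intermediate
7 | 4-bromobenzene-1,3-diol (4-bromoresorcinol) | Oc1ccc(Br)c(O)c1 | starting material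
8 | geraniol, (2E)-3,7-dimethylocta-2,6-dien-1-ol | OC/C=C(\C)CCC=C(C)C | starting material
9 | 4-bromo-6-[(2E)-3,7-dimethylocta-2,6-dien-1-yl]benzene-1,3-diol | Oc1cc(O)c(C/C=C(\C)CCC=C(C)C)cc1Br | intermediate
10 | diallyl 2-({2-bromo-4-[(2E)-3,7-dimethylocta-2,6-dien-1-yl]-5-hydroxyphenoxy}methyl)-2-{2-methoxy-4-[(triisopropylsilyl)oxy]phenyl}malonate | COc1cc(O[Si](C(C)C)(C(C)C)C(C)C)ccc1C(COc1cc(O)c(C/C=C(\C)CCC=C(C)C)cc1Br)(C(=O)OCC=C)C(=O)OCC=C | intermediate
11 | diallyl 2-({2-bromo-4-[(2E)-3,7-dimethylocta-2,6-dien-1-yl]-5-[(triisopropylsilyl)oxy]phenoxy}methyl)-2-{2-methoxy-4-[(triisopropylsilyl)oxy]phenyl}malonate | COc1cc(O[Si](C(C)C)(C(C)C)C(C)C)ccc1C(COc1cc(O[Si](C(C)C)(C(C)C)C(C)C)c(C/C=C(\C)CCC=C(C)C)cc1Br)(C(=O)OCC=C)C(=O)OCC=C | intermediate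
12 | aryllithium from 11 (lithium in place of bromine) | COc1cc(O[Si](C(C)C)(C(C)C)C(C)C)ccc1C(COc1cc(O[Si](C(C)C)(C(C)C)C(C)C)c(C/C=C(\C)CCC=C(C)C)cc1[Li])(C(=O)OCC=C)C(=O)OCC=C | intermediate
13 | lithium hemiketal: lithium 4-(allyloxy)-3-(allyloxycarbonyl)chroman-4-olate carrying the substituents of 14 | COc1cc(O[Si](C(C)C)(C(C)C)C(C)C)ccc1C1(C(=O)OCC=C)COc2cc(O[Si](C(C)C)(C(C)C)C(C)C)c(C/C=C(\C)CCC=C(C)C)cc2C1(O[Li])OCC=C | intermediate
14 | allyl 6-[(2E)-3,7-dimethylocta-2,6-dien-1-yl]-3-{2-methoxy-4-[(triisopropylsilyl)oxy]phenyl}-4-oxo-7-[(triisopropylsilyl)oxy]chromane-3-carboxylate (racemic) | COc1cc(O[Si](C(C)C)(C(C)C)C(C)C)ccc1C1(C(=O)OCC=C)COc2cc(O[Si](C(C)C)(C(C)C)C(C)C)c(C/C=C(\C)CCC=C(C)C)cc2C1=O | intermediate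
15 | (3S)-6-[(2E)-3,7-dimethylocta-2,6-dien-1-yl]-3-{2-methoxy-4-[(triisopropylsilyl)oxy]phenyl}-7-[(triisopropylsilyl)oxy]chroman-4-one | COc1cc(O[Si](C(C)C)(C(C)C)C(C)C)ccc1[C@H]1COc2cc(O[Si](C(C)C)(C(C)C)C(C)C)c(C/C=C(\C)CCC=C(C)C)cc2C1=O | intermediate
16 | (3S)-6-[(2E)-3,7-dimethylocta-2,6-dien-1-yl]-7-hydroxy-3-(4-hydroxy-2-methoxyphenyl)chroman-4-one | COc1cc(O)ccc1[C@H]1COc2cc(O)c(C/C=C(\C)CCC=C(C)C)cc2C1=O | target

**Count and risks**

Total steps: 10. Longest linear sequence: 9 (steps 1–4 and 6–10; step 5 is the side branch).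

Steps most likely to fail:

Step 6. The displacement at the neopentylic CH2 of 6 may be too slow, so that alkylation of the hydrazide or retro-aldol loss of formaldehyde takes over, and O-alkylation may spread over both phenols of 9. The fallback forms the C2–C3 bond instead of the O1–C2 bond; it sets out from 9 and 5 and comes back at 11. Diol 9 is alkylated at its more acidic oxygen (ortho to bromine) with NaH (1 equiv) and chloromethyl methyl sulfide in DMF to give 4-bromo-2-geranyl-5-[(methylsulfanyl)methoxy]phenol F1. Silylation (TIPSOTf, 2,6-lutidine) gives the silyl ether F2, and SO2Cl2 in CH2Cl2 at −78 °C exchanges the sulfide for chloride to give the aryl chloromethyl ether F3. Malonate 5 is deprotonated with NaH in THF to its sodium enolate F4, which is C-alkylated by F3 to give 11 directly.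

Step 8. n-BuLi may add to an allyl ester before the exchange, the aryllithium may be protonated, or the released allyloxide may open the product by retro-Claisen cleavage. The fallback closes the same bond by electrophilic instead of anionic chemistry; it sets out from 6 and 8 and comes back at 14. Resorcinol and 8 (BF3·OEt2, dioxane) give 4-[(2E)-3,7-dimethylocta-2,6-dien-1-yl]benzene-1,3-diol F5. Mitsunobu coupling with 6 at the unhindered hydroxyl para to the geranyl group gives the aryl ether F6, and TIPSOTf/2,6-lutidine gives the bis-silyl ether F7. LiOH (1 equiv, THF/H2O, 0 °C) cleaves one allyl ester to the malonic half acid F8, and (COCl)2 with catalytic DMF gives the acid chloride F9, which cannot form a ketene. SnCl4 with 2,6-di-tert-butylpyridine in CH2Cl2 at −78 °C should then close ring C by Friedel–Crafts acylation at the position ortho to O1 and para to the silyloxy group, giving 14.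

Step 9. Enantiofacial discrimination in the protonation may be poor, since the aryl group has only one ortho substituent, and the product may partly racemise during the reaction. The fallback sets the centre by reduction under dynamic kinetic resolution; it sets out from 14 and comes back at 15. Pd(PPh3)4 with HCO2H in THF gives the racemic ketone F10. Asymmetric transfer hydrogenation with RuCl(p-cymene)[(S,S)-TsDPEN] and HCO2H/Et3N in EtOAc, during which C3 epimerises rapidly, should give the cis-(3S,4S)-chroman-4-ol F11. Dess–Martin periodinane in CH2Cl2 at 0 °C oxidises F11 to 15 without touching C3.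

**Further compounds**

F1 | step 6 | 4-bromo-2-[(2E)-3,7-dimethylocta-2,6-dien-1-yl]-5-[(methylsulfanyl)methoxy]phenol | CSCOc1cc(O)c(C/C=C(\C)CCC=C(C)C)cc1Br
F2 | step 6 | {4-bromo-2-[(2E)-3,7-dimethylocta-2,6-dien-1-yl]-5-[(methylsulfanyl)methoxy]phenoxy}triisopropylsilane | CSCOc1cc(O[Si](C(C)C)(C(C)C)C(C)C)c(C/C=C(\C)CCC=C(C)C)cc1Br
F3 | step 6 | {4-bromo-5-(chloromethoxy)-2-[(2E)-3,7-dimethylocta-2,6-dien-1-yl]phenoxy}triisopropylsilane | ClCOc1cc(O[Si](C(C)C)(C(C)C)C(C)C)c(C/C=C(\C)CCC=C(C)C)cc1Br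
F4 | step 6 | sodium enolate of diallyl 2-{2-methoxy-4-[(triisopropylsilyl)oxy]phenyl}malonate | COc1cc(O[Si](C(C)C)(C(C)C)C(C)C)ccc1C(C(=O)OCC=C)=C([O-])OCC=C.[Na+]
F5 | step 8 | 4-[(2E)-3,7-dimethylocta-2,6-dien-1-yl]benzene-1,3-diol | Oc1ccc(C/C=C(\C)CCC=C(C)C)c(O)c1
F6 | step 8 | diallyl 2-({4-[(2E)-3,7-dimethylocta-2,6-dien-1-yl]-3-hydroxyphenoxy}methyl)-2-{2-methoxy-4-[(triisopropylsilyl)oxy]phenyl}malonate | COc1cc(O[Si](C(C)C)(C(C)C)C(C)C)ccc1C(COc1ccc(C/C=C(\C)CCC=C(C)C)c(O)c1)(C(=O)OCC=C)C(=O)OCC=C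
F7 | step 8 | diallyl 2-({4-[(2E)-3,7-dimethylocta-2,6-dien-1-yl]-3-[(triisopropylsilyl)oxy]phenoxy}methyl)-2-{2-methoxy-4-[(triisopropylsilyl)oxy]phenyl}malonate | COc1cc(O[Si](C(C)C)(C(C)C)C(C)C)ccc1C(COc1ccc(C/C=C(\C)CCC=C(C)C)c(O[Si](C(C)C)(C(C)C)C(C)C)c1)(C(=O)OCC=C)C(=O)OCC=C
F8 | step 8 | 3-(allyloxy)-2-({4-[(2E)-3,7-dimethylocta-2,6-dien-1-yl]-3-[(triisopropylsilyl)oxy]phenoxy}methyl)-2-{2-methoxy-4-[(triisopropylsilyl)oxy]phenyl}-3-oxopropanoic acid | COc1cc(O[Si](C(C)C)(C(C)C)C(C)C)ccc1C(COc1ccc(C/C=C(\C)CCC=C(C)C)c(O[Si](C(C)C)(C(C)C)C(C)C)c1)(C(=O)O)C(=O)OCC=C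
F9 | step 8 | acid chloride of F8 | COc1cc(O[Si](C(C)C)(C(C)C)C(C)C)ccc1C(COc1ccc(C/C=C(\C)CCC=C(C)C)c(O[Si](C(C)C)(C(C)C)C(C)C)c1)(C(=O)Cl)C(=O)OCC=C
F10 | step 9 | racemic 6-[(2E)-3,7-dimethylocta-2,6-dien-1-yl]-3-{2-methoxy-4-[(triisopropylsilyl)oxy]phenyl}-7-[(triisopropylsilyl)oxy]chroman-4-one | COc1cc(O[Si](C(C)C)(C(C)C)C(C)C)ccc1C1COc2cc(O[Si](C(C)C)(C(C)C)C(C)C)c(C/C=C(\C)CCC=C(C)C)cc2C1=O
F11 | step 9 | (3S,4S)-6-[(2E)-3,7-dimethylocta-2,6-dien-1-yl]-3-{2-methoxy-4-[(triisopropylsilyl)oxy]phenyl}-7-[(triisopropylsilyl)oxy]chroman-4-ol (cis) | COc1cc(O[Si](C(C)C)(C(C)C)C(C)C)ccc1[C@H]1COc2cc(O[Si](C(C)C)(C(C)C)C(C)C)c(C/C=C(\C)CCC=C(C)C)cc2[C@H]1O
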